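The substrate is charged with none of its other forms beside it, and in each flask we ask which form holds most of it when we stop. The partner stands in no step with those forms, so solid reagent and partner drop out of the reckoning.

    solid reagent ⇌ partner, rate k1*(cs1 - [partner]) while solid is left; crystals form when [partner] > cs1 (cs1 = 0.70 M, k1 = 0.0113 min⁻¹)
    intermediate A ⇌ intermediate B (K2 = 1.56, k2 = 0.00579 min⁻¹)
    substrate ⇌ product (K3 = 0.566, k3 = 9.70 × 10⁻⁴ min⁻¹)
    substrate ⇌ intermediate A (K4 = 11, k4 = 6.19 × 10⁻⁴ min⁻¹)

all flasks: substrate 1.0 M; solid reagent 2.50 M

| run | time |
|---|---|
| grey | 15 h |
| violet | 45 h |
| ochre | 140 h |

- which of these there is most of at the end, counted by the substrate in it, grey (product / substrate / intermediate B / intermediate A)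
- which of these there is most of at the end, counted by the substrate in it, violet (product / substrate / intermediate B / intermediate A)
- which of these there is most of at the end, counted by the substrate in it, ochre (product / substrate / intermediate B / intermediate A)
- how much there is at the end of the one of these that leads, in percent of the substrate charged: grey
- how much there is at the end of the one of these that leads, in percent of the substrate charged: violet
- how much there is at the end of the one of these that leads, in percent of the substrate charged: ochre

Where does the flask come to rest? Counting substrate as one, the equilibrium weights add up to 29.7. An even split of the forms would give each a quarter, but intermediate B's rest share is 57.7% and substrate's is 3.36%. These rest shares, not zero, are the zero of our scale.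

How fast does the flask get there? Substrate and product relax together at 0.00268 min⁻¹, which is faster than substrate passes to intermediate A. Because of this we treat the two as one pool in pre-equilibrium, with substrate at 63.9% of it. Intermediate A and intermediate B relax faster still, so the pair keeps step. The pool then drains at 3.95 × 10⁻⁴ min⁻¹, our leak constant: the forward constant into intermediate A times substrate's share of the pool.

What stands at each stop? In our estimate each form starts from its place just after the pool has formed, and we let its distance from its rest share shrink as the exponential of minus the leak constant times the time. That fraction is 0.701 at 15 h, 0.344 at 45 h and 0.0361 at 140 h.

So for grey we expect substrate at 45.7%. For violet we expect intermediate B at 37.9%, and for ochre intermediate B at 55.6%.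

The forecast, reckoned on two rates with the words "The three-pool system has eigenvalues", names substrate at 41.6% for grey, intermediate B at 38.5% for violet and intermediate B at 55.5% for ochre. Its grey figure is lower than ours.

The simulation gives substrate at 41.6% for grey, intermediate B at 38.4% for violet and intermediate B at 55.5% for ochre. In violet, substrate and product relax by their step alone, both ways together, with a half-life of 4.30 h, shorter than the 29.2 h half-life of the leak constant. For the violet flask read at 3.0 d, the leak constant puts intermediate B at 47.3%, and that reading holds 47.3%.

The constants were chosen freely; what happens was integrated by code.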